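The trap in these readings is that a straight line fits them so well that I could extend it to 20 h and stop.

- beta: starting material 0.50 M; gas 80 mM (held); free catalyst 5.9 mol%; the very flask that is asked about, followed so far
- flask: starting material 0.50 M; gas 80 mM (held); free catalyst 5.9 mol%; time 20 h

beta run (percent of the starting material charged)

| time / h | target / % | starting material / % |
|---|---|---|
| 0.417 | 0.3 | 95.0 |
| 1.33 | 3.5 | 91.2 |
| 2.00 | 6.2 | 88.7 |
| 3.00 | 10.4 | 84.5 |
| 5.00 | 18.7 | 76.3 |
| 6.00 | 22.7 | 72.0 |

(scatter of a reading: 0.3 percentage points)

- the analysis behind the earlier runs scatters by 0.3 percentage points, standard deviation
- at the start none of the gas is in solution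

- south-east: doubling the amount of free catalyst, all else as stated
- south: doubling the saturation concentration of gas, all else as stated
- west: doubling the transfer coefficient of the gas, all else as stated

- how much target there is at 20 h, in percent of the starting material charged
- the change that raises the amount of target at 20 h, in percent of the starting material charged most ("none" if none brings more than 2 percentage points) (south-east / south / west / none)
- amount of target at 20 h, in percent of the starting material charged, after west

I begin with the slope between the readings at 2.00 h and 6.00 h, and its intercept on the time axis:

s = 0.0413 /h of the charge, lag = 0.497 h

Dividing s by the catalyst charged gives my carried quantity, the turnover rate n, target made per hour per catalyst charged (the turnover frequency):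

n = 0.699 /h

At 6.00 h, starting material and target fall 5.30% short of the charge. I read this as starting material held on the catalyst, a share h of it:

h = 0.898

My first round is the line itself:

y = s(t − lag) = 80.5%

That leaves 14.2% of the starting material free, and I do not expect so little to keep the catalyst held. I therefore let the held share follow c(starting material)/(c(starting material) + K), with K = 8.15% of the charge from the reading at 6.00 h, and put the first answer back in:

y = (s/h)(t − lag) − K ln(94.7%/14.2%) = 74.1%

I commit to that figure. Doubling the catalyst doubles the places at the same n, and the line then reaches the charge by 12.6 h. Faster gas could lift the rate by a factor of 1.11 at best in my reckoning, less than the catalyst's factor of two. Even if the whole lag were the gas filling, doubling the transfer would halve it and gain 1 percentage point, below the margin; the catalyst may well fill for part of that lag, so I expect about 74.1% after west. My choice is south-east.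

The forecast differs: 78%, south, and 85% after west, on the ground that “Doubling the gas saturation doubles the rate in either case”.

The flask gives 73.0%, south-east as the best change, and 73.1% after west.

    coupling partner + free catalyst ⇌ catalyst intermediate A (K = 270 /M, k = 9.20 /M/min)
    starting material + catalyst intermediate A → catalyst intermediate B (k = 0.170 /M/min)
    catalyst intermediate B → catalyst intermediate C (k = 0.0180 /min)
    catalyst intermediate C → free catalyst + target (k = 0.0680 /min)
    gas ⇌ coupling partner, rate k5*(csat - [coupling partner]) (kL = 0.130 /min)

In this flask at 2.00 h, catalyst intermediate B, the resting state, holds 65.0% of the catalyst; its exit half-life of 38.5 min is the longest, against 0.20 h for catalyst intermediate A at 6.76 h and 5.33 min for the gas, and exit constant times share gives 0.702 /h beside n = 0.699 /h. The south-east flask, where n carried over put the end at 12.6 h, gains 26 points, while the south flask gains 0.85 points.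

The numbers in the tables were generated by integration with constants of no real substance; the scatter is artificial.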